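Dividing a stay in a vessel by a time read off the runs is an easy step, and it ranks these set-ups.

| flask | starting material | partner | base | protic impurity | remark | time |
|---|---|---|---|---|---|---|
| alpha | 0.10 M | 0.12 M | 0.010 M | 2 mM | run made earlier |  |
| beta | 0.10 M | 0.17 M | 0.010 M | 2 mM | run made earlier |  |
| epsilon | 0.10 M | 0.26 M | 0.010 M | 2 mM | run made earlier |  |
| eta | 0.15 M | 0.12 M | 0.010 M | 2 mM | run made earlier |  |
| dawn | 0.10 M | 0.120 M (fed, over 1.20 h) | 0.0100 M | 2.00 mM | a stirred flask in which partner is dosed at a steady rate over 1.20 h without added volume, worked up at 1.5 h | 1.5 h |
| noon | 0.10 M | 0.120 M | 0.0100 M | 2.00 mM | one stirred flow tank at steady state, fed with the mixture as stated, mean residence time 1.5 h |  |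
| winter | 0.10 M | 0.120 M | 0.0100 M | 2.00 mM | everything together in a closed stirred flask, run for 1.5 h | 1.5 h |
| midnight | 0.10 M | 0.120 M | 0.0100 M | 2.00 mM | a single well-mixed tank run continuously and read at steady state, 4.50 h in it on average |  |

- alpha (time / min: target / %): 25.0: 3.9; 50.0: 5.5; 60.0: 5.9; 90.0: 7.0
- beta (time / min: target / %): 15.0: 3.7; 25.0: 4.2; 40.0: 6.0; 50.0: 8.5
- epsilon (time / min: target / %): 4.00: 0.8; 10.0: 3.5; 25.0: 7.7; 50.0: 11.6
- eta (time / min: target / %): 15.0: 1.9; 25.0: 3.6; 40.0: 3.8; 50.0: 4.9

(standard deviation of a reading: 0.5 percentage points)

- the stated concentrations are those of everything mixed, before any reaction; amounts are the same in each set-up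
- the feed brings no volume worth counting
- the earlier runs were made in a closed, stirred flask

1. the set-up with the highest amount of target at the outlet or at the end, in percent of the starting material put in ("none" if the first two lie within 2 percentage points) (dawn / noon / winter / midnight / none)
2. amount of target at the outlet or at the end, in percent of the starting material put in, dawn
3. amount of target at the outlet or at the end, in percent of the starting material put in, noon
4. amount of target at the outlet or at the end, in percent of the starting material put in, winter
5. amount of target at the outlet or at the end, in percent of the starting material put in, midnight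

My reading of the bend in the target curves is that starting material also leaves by a path second order in itself, so the target rate falls as 1/(θ + t). In epsilon, the mean rate up to 10.0 min is 2.24 times the rate from 25.0 min to 50.0 min. Setting that ratio against the midpoints of the two spans gives

θ = 21.1 min

This is the clearing time, read off scattered readings, the time in which that path takes starting material to half of its charge. The turnover count N = t/θ (a Damköhler number) says how many clearing times a stay holds. With g the gain from alpha at 90.0 min, the reckoning is:

g = 4.22%, closed flask: y = g ln(1 + N)

tank: a = (√(1 + 4N) − 1)/(2N), y = g N a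

winter: N = 4.26, y = 7.0%, the alpha reading

noon: N = 4.26, a = 0.381, y = 6.85%

midnight: N = 12.8, a = 0.243, y = 13.1%

So in this reckoning midnight stands higher than noon and winter. One number is not enough for dawn, which needs a second count, U = 3.41, for the feed, with the target rate taken in proportion to the partner dosed so far:

dawn: y = 3.13%

Eta tests the form. With θ and g scaled down by its charge of starting material, 0.15 M, the reckoning gives 4.26% target at 50.0 min against a reading of 4.9%.

The forecast gives 3% for dawn, 5.4% for noon, 7% for winter and 6.8% for midnight, with best none, and says “I assume the base is dying”. It parts from my reckoning at midnight.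

The flask gives 3.51% for dawn, 6.87% for noon, 7.44% for winter and 12.5% for midnight, so the best is midnight.

    2 starting material → homo dimer (k = 0.180 M⁻¹ min⁻¹)
    starting material + released group ⇌ idle adduct, settled at all times (K = 310 M⁻¹)
    base + released group ⇌ salt, settled at all times (K = 1.50 × 10⁵ M⁻¹)
    starting material + partner + released group → target + 2 released group (k = 1.90 M⁻² min⁻¹)
    partner + protic impurity → quenched reagent (k = 9.00 M⁻¹ min⁻¹)
    starting material + partner → target + released group (k = 0.0170 M⁻¹ min⁻¹)

Midnight stands 5.7 percentage points above the forecast. Its tank holds starting material at 0.0249 M, which is 24.9% of the charge, where the count gave 24.3%. At 15.0 h, dawn has N = 42.7, and the same g and θ reckon 12.1% target. Dawn then holds 11.1% target.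

All runs stem from a simulated flask on assumed constants, and the scatter is random.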